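**Retrosynthetic overview**

1. Target 23 comes from 22 by one hydrogenolysis of two benzyl ethers and one 2-naphthylmethyl ether.
2. Key disconnection of 22: O1–C7a and C3–C3a of the dihydrobenzofuran, giving a 3-methoxyaryne (from silyl triflate 16) and the erythro epoxy alkoxide of 19. Enabling feature: the C3a–C7a edge of the benzene ring lies next to the C4 methoxy group, which sends an oxygen nucleophile to C7a and leaves the carbanion at C3a; O1–C2–C3–CH2OH is a 1-aryl-2,3-epoxypropan-1-ol in disguise.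
3. 16 comes from bromophenol 13 (retro-Brook rearrangement, triflation); 13 from oxolane 11; 11 from epoxy cinnamyl ether 10 by titanocene radical cyclization (C3–C4 bond of the oxolane); 10 from epoxy alcohol 9 and cinnamyl bromide 6.
4. All absolute configuration comes from two Sharpless kinetic resolutions of aryl vinyl carbinols (9 with L-(+)-DIPT, 19 with D-(−)-DIPT).
5. Ring order: the three benzene rings are bought, the oxolane is closed in step 8, the dihydrofuran ring is closed last in step 14.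

Key step: step 14

Assumption: compounds 1, 7 and 17 are taken as commercial, and in each kinetic resolution the epoxy alcohol formed from the fast-reacting enantiomer is the material carried on.

**Route**

Step 1
Reactants: 1 (4-bromo-3,5-dimethoxyphenyl)methanol
Product: 3 [4-bromo-3-methoxy-5-(prop-2-en-1-yloxy)phenyl]methanol, via sodium phenolate 2 (not isolated)
Conditions: EtSNa (2.2 equiv), DMF, 110 °C; then allyl bromide, 0 °C to rt
Reagents that add atoms: allyl bromide, C=CCBr
Why: Thiolate SN2 demethylation cleaves one of the two equivalent methyl ethers and then stops because the phenolate formed deactivates the ring, and this phenolate (not the neutral benzylic alcohol) is O-allylated in the same pot (Williamson ether synthesis), which breaks the symmetry of the ring with a group that can later be removed beside benzyl-type ethers.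

Step 2
Reactants: 3 [4-bromo-3-methoxy-5-(prop-2-en-1-yloxy)phenyl]methanol
Product: 4 4-bromo-3-methoxy-5-(prop-2-en-1-yloxy)benzaldehyde
Conditions: MnO2, CH2Cl2, rt
Reagents that add atoms: none
Why: MnO2 oxidises the benzylic alcohol to the aldehyde and stops there, leaving the allyl ether and the aryl bromide untouched (heterogeneous benzylic oxidation).

Step 3
Reactants: 4 4-bromo-3-methoxy-5-(prop-2-en-1-yloxy)benzaldehyde
Product: 5 rac-1-[4-bromo-3-methoxy-5-(prop-2-en-1-yloxy)phenyl]prop-2-en-1-ol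
Conditions: vinylMgBr, THF, −78 to 0 °C; aq NH4Cl
Reagents that add atoms: vinylmagnesium bromide, C=C[Mg]Br
Why: Grignard addition to the aldehyde is much faster at low temperature than any exchange at the hindered aryl bromide; the new carbinol centre is racemic and is erased in step 4.

Step 4
Reactants: 5 rac-1-[4-bromo-3-methoxy-5-(prop-2-en-1-yloxy)phenyl]prop-2-en-1-ol
Product: 6 2-bromo-5-[(1E)-3-bromoprop-1-en-1-yl]-1-methoxy-3-(prop-2-en-1-yloxy)benzene
Conditions: PBr3, Et2O, 0 °C
Reagents that add atoms: phosphorus tribromide, BrP(Br)Br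
Why: PBr3 brominates the aryl vinyl carbinol with allylic transposition (SN2'/ion-pair pathway) to the conjugated, thermodynamically preferred (E)-cinnamyl bromide.

Step 5
Reactants: 7 3-(benzyloxy)-4-methoxybenzaldehyde
Product: 8 rac-1-[3-(benzyloxy)-4-methoxyphenyl]prop-2-en-1-ol
Conditions: vinylMgBr, THF, −78 to 0 °C; aq NH4Cl
Reagents that add atoms: vinylmagnesium bromide, C=C[Mg]Br
Why: Grignard addition of the vinyl group to the aldehyde; the racemate is intended because step 6 resolves it.

Step 6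
Reactants: 8 rac-1-[3-(benzyloxy)-4-methoxyphenyl]prop-2-en-1-ol
Product: 9 (S)-[3-(benzyloxy)-4-methoxyphenyl][(2R)-oxiran-2-yl]methanol (erythro)
Conditions: Ti(OiPr)4, L-(+)-DIPT, t-BuOOH (0.45 equiv), 4 Å MS, CH2Cl2, −20 °C
Reagents that add atoms: tert-butyl hydroperoxide, CC(C)(C)OO
Why: Sharpless kinetic resolution: with L-(+)-DIPT the (R)-alcohol is epoxidised far faster than its enantiomer and with the erythro selectivity typical of secondary allylic alcohols, which sets the carbinol centre (S by name only because the oxiranyl group now outranks the aryl group; it becomes C2 of the oxolane) and the (R)-oxirane centre, and the unreacted (S)-alcohol is separated.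

Step 7
Reactants: 9 (S)-[3-(benzyloxy)-4-methoxyphenyl][(2R)-oxiran-2-yl]methanol; 6 2-bromo-5-[(1E)-3-bromoprop-1-en-1-yl]-1-methoxy-3-(prop-2-en-1-yloxy)benzene
Product: 10 (2R)-2-[(S)-[3-(benzyloxy)-4-methoxyphenyl]({(2E)-3-[4-bromo-3-methoxy-5-(prop-2-en-1-yloxy)phenyl]prop-2-en-1-yl}oxy)methyl]oxirane
Conditions: NaH, THF–DMF, 0 °C; then 6, Bu4NI (cat.), 0 °C to rt
Reagents that add atoms: none
Why: Williamson etherification of the sodium alkoxide with the reactive allylic bromide at 0 °C, expected to be faster than Payne rearrangement of the epoxy alkoxide; no stereocentre is touched.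

Step 8
Reactants: 10 (2R)-2-[(S)-[3-(benzyloxy)-4-methoxyphenyl]({(2E)-3-[4-bromo-3-methoxy-5-(prop-2-en-1-yloxy)phenyl]prop-2-en-1-yl}oxy)methyl]oxirane
Product: 11 [(2R,3S,4S)-2-[3-(benzyloxy)-4-methoxyphenyl]-4-{[4-bromo-3-methoxy-5-(prop-2-en-1-yloxy)phenyl]methyl}oxolan-3-yl]methanol
Conditions: Cp2TiCl2 (titanocene dichloride), Zn dust, THF, rt, slow addition of 10; then dilute HCl, 0 °C
Reagents that add atoms: none
Why: Cp2TiCl (trivalent titanium, made in the flask) opens the oxirane by single-electron transfer to the secondary β-titanoxy radical, which cyclises 5-exo-trig onto the styrene-type double bond through a chair-like transition state with the C2 aryl group pseudo-equatorial, so that the new C3 and C4 centres should come out 2,3-trans and 3,4-cis (titanocene-mediated reductive epoxide–alkene radical cyclization, a known entry to 2-aryl-3-hydroxymethyl-4-benzyl oxolanes); the benzylic radical is reduced by a second Cp2TiCl and protonated on work-up.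

Step 9
Reactants: 11 [(2R,3S,4S)-2-[3-(benzyloxy)-4-methoxyphenyl]-4-{[4-bromo-3-methoxy-5-(prop-2-en-1-yloxy)phenyl]methyl}oxolan-3-yl]methanol
Product: 12 (2R,3S,4S)-2-[3-(benzyloxy)-4-methoxyphenyl]-4-{[4-bromo-3-methoxy-5-(prop-2-en-1-yloxy)phenyl]methyl}-3-[(naphthalen-2-ylmethoxy)methyl]oxolane
Conditions: NaH, 2-(bromomethyl)naphthalene, Bu4NI (cat.), THF–DMF, 0 °C to rt
Reagents that add atoms: 2-(bromomethyl)naphthalene, BrCc1ccc2ccccc2c1
Why: Williamson ether synthesis on the primary alcohol; the 2-naphthylmethyl ether tolerates butyllithium, fluoride and alkoxides and is hydrogenolysed more readily than a benzyl ether at the end.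

Step 10
Reactants: 12 (2R,3S,4S)-2-[3-(benzyloxy)-4-methoxyphenyl]-4-{[4-bromo-3-methoxy-5-(prop-2-en-1-yloxy)phenyl]methyl}-3-[(naphthalen-2-ylmethoxy)methyl]oxolane
Product: 13 2-bromo-5-{[(3S,4S,5R)-5-[3-(benzyloxy)-4-methoxyphenyl]-4-[(naphthalen-2-ylmethoxy)methyl]oxolan-3-yl]methyl}-3-methoxyphenol
Conditions: Pd(PPh3)4 (cat.), morpholine, THF, rt
Reagents that add atoms: none
Why: Zerovalent palladium ionises the aryl allyl ether to a π-allyl complex that is captured by morpholine (Tsuji–Trost deallylation), freeing only the phenol next to the bromine; benzyl-type ethers and the hindered aryl bromide are not affected at room temperature.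

Step 11
Reactants: 13 2-bromo-5-{[(3S,4S,5R)-5-[3-(benzyloxy)-4-methoxyphenyl]-4-[(naphthalen-2-ylmethoxy)methyl]oxolan-3-yl]methyl}-3-methoxyphenol
Product: 16 5-{[(3S,4S,5R)-5-[3-(benzyloxy)-4-methoxyphenyl]-4-[(naphthalen-2-ylmethoxy)methyl]oxolan-3-yl]methyl}-3-methoxy-2-(trimethylsilyl)phenyl trifluoromethanesulfonate, via aryl trimethylsilyl ether 14 (not isolated), via lithium 2-silylphenolate 15 (not isolated)
Conditions: (Me3Si)2NH, THF, 65 °C, evaporate; n-BuLi, THF, −100 to −78 °C; Tf2O, −78 °C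
Reagents that add atoms: hexamethyldisilazane, C[Si](C)(C)N[Si](C)(C)C; trifluoromethanesulfonic anhydride, O=S(=O)(OS(=O)(=O)C(F)(F)F)C(F)(F)F
Why: O-Silylation, bromine–lithium exchange and 1,3 O-to-C silyl migration (retro-Brook rearrangement) place the silyl group on the carbon between the two oxygens, and the lithium phenolate formed is triflated in the same flask, the standard way from 2-bromophenols to 2-(trimethylsilyl)aryl triflates.

Step 12
Reactants: 17 4-(benzyloxy)-3-methoxybenzaldehyde
Product: 18 rac-1-[4-(benzyloxy)-3-methoxyphenyl]prop-2-en-1-ol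
Conditions: vinylMgBr, THF, −78 to 0 °C; aq NH4Cl
Reagents that add atoms: vinylmagnesium bromide, C=C[Mg]Br
Why: Grignard addition of the vinyl group to the aldehyde; the racemate is resolved in step 13.

Step 13
Reactants: 18 rac-1-[4-(benzyloxy)-3-methoxyphenyl]prop-2-en-1-ol
Product: 19 (R)-[4-(benzyloxy)-3-methoxyphenyl][(2S)-oxiran-2-yl]methanol (erythro)
Conditions: Ti(OiPr)4, D-(−)-DIPT, t-BuOOH (0.45 equiv), 4 Å MS, CH2Cl2, −20 °C
Reagents that add atoms: tert-butyl hydroperoxide, CC(C)(C)OO
Why: Sharpless kinetic resolution: with D-(−)-DIPT the (S)-alcohol is epoxidised fast and erythro-selectively, which sets the carbinol centre (future C2 of the dihydrobenzofuran, carried on with retention) and the (S)-oxirane carbon (future C3 after inversion); the unreacted (R)-alcohol is separated.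

Step 14
Reactants: 16 5-{[(3S,4S,5R)-5-[3-(benzyloxy)-4-methoxyphenyl]-4-[(naphthalen-2-ylmethoxy)methyl]oxolan-3-yl]methyl}-3-methoxy-2-(trimethylsilyl)phenyl trifluoromethanesulfonate; 19 (R)-[4-(benzyloxy)-3-methoxyphenyl][(2S)-oxiran-2-yl]methanol
Product: 22 [(2S,3R)-2-[4-(benzyloxy)-3-methoxyphenyl]-6-{[(3S,4S,5R)-5-[3-(benzyloxy)-4-methoxyphenyl]-4-[(naphthalen-2-ylmethoxy)methyl]oxolan-3-yl]methyl}-4-methoxy-2,3-dihydro-1-benzofuran-3-yl]methanol, via aryne 20 (not isolated), via aryl anion 21 (not isolated)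
Conditions: 19 (3 equiv), NaH, THF, 0 °C; then CsF, 18-crown-6, slow addition of 16, 0 °C to rt; aq NH4Cl
Reagents that add atoms: none
Why: Proposed new method: fluoride removes the silyl group of 16 and triflate leaves to give the 3-methoxyaryne 20; the sodium alkoxide of 19 adds to the aryne carbon remote from the methoxy group (future C7a), because the methoxy group polarises the aryne and stabilises the carbanion that develops next to it at C3a, and the resulting aryl anion 21 opens the oxirane at its internal carbon and releases the primary alkoxide that becomes the hydroxymethyl group. The closest known reaction types are nucleophile addition to an aryne with intramolecular capture of the aryl anion (aryne annulation) and the Parham cyclization of 2-lithioaryl glycidyl ethers, which is known to give 3-(hydroxymethyl)-2,3-dihydrobenzofurans by the exo mode; what is new is running both in one flask with an epoxy alkoxide. The dihydrofuran ring is closed by intermolecular O-arylation (O1–C7a) followed by an anionic 5-exo-tet C–C closure (C3a–C3). C2 is carried unchanged from the carbinol carbon of 19 because no bond to it is broken, and the new centre C3 arises by inversion at the (S)-oxirane carbon, so the erythro epoxy alcohol should give the trans-(2S,3R) ring. The step needs regioselective addition to the aryne (secured by the C4 methoxy group), exo rather than 6-endo opening (secured by the five-membered transition state) and cyclisation of the aryl anion before it is protonated (secured by the fully deprotonated, aprotic medium and the excess of 19, which also keeps the product alkoxide from competing for the aryne).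

Step 15
Reactants: 22 [(2S,3R)-2-[4-(benzyloxy)-3-methoxyphenyl]-6-{[(3S,4S,5R)-5-[3-(benzyloxy)-4-methoxyphenyl]-4-[(naphthalen-2-ylmethoxy)methyl]oxolan-3-yl]methyl}-4-methoxy-2,3-dihydro-1-benzofuran-3-yl]methanol
Product: 23 5-[(2R,3S,4S)-4-{[(2S,3R)-2-(4-hydroxy-3-methoxyphenyl)-3-(hydroxymethyl)-4-methoxy-2,3-dihydro-1-benzofuran-6-yl]methyl}-3-(hydroxymethyl)oxolan-2-yl]-2-methoxyphenol (target)
Conditions: H2 (1 atm), palladium on carbon (Pd/C), EtOAc–MeOH, rt
Reagents that add atoms: none
Why: Hydrogenolysis removes the two aryl benzyl ethers and the 2-naphthylmethyl ether, all of which should cleave faster than the benzylic C–O bonds of the two oxygen heterocycles if the reaction is stopped at full deprotection; no stereocentre is affected.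

**Compound list**

1 | (4-bromo-3,5-dimethoxyphenyl)methanol | COc1cc(CO)cc(OC)c1Br | starting material
2 | sodium 2-bromo-5-(hydroxymethyl)-3-methoxyphenolate | COc1cc(CO)cc([O-])c1Br.[Na+] | intermediate (not isolated)
3 | [4-bromo-3-methoxy-5-(prop-2-en-1-yloxy)phenyl]methanol | COc1cc(CO)cc(OCC=C)c1Br | intermediate
4 | 4-bromo-3-methoxy-5-(prop-2-en-1-yloxy)benzaldehyde | COc1cc(C=O)cc(OCC=C)c1Br | intermediate
5 | rac-1-[4-bromo-3-methoxy-5-(prop-2-en-1-yloxy)phenyl]prop-2-en-1-ol | COc1cc(C(O)C=C)cc(OCC=C)c1Br | intermediate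
6 | 2-bromo-5-[(1E)-3-bromoprop-1-en-1-yl]-1-methoxy-3-(prop-2-en-1-yloxy)benzene | COc1cc(/C=C/CBr)cc(OCC=C)c1Br | intermediate
7 | 3-(benzyloxy)-4-methoxybenzaldehyde | COc1ccc(C=O)cc1OCc1ccccc1 | starting material
8 | rac-1-[3-(benzyloxy)-4-methoxyphenyl]prop-2-en-1-ol | COc1ccc(C(O)C=C)cc1OCc1ccccc1 | intermediate
9 | (S)-[3-(benzyloxy)-4-methoxyphenyl][(2R)-oxiran-2-yl]methanol | COc1ccc([C@H](O)[C@H]2CO2)cc1OCc1ccccc1 | intermediate
10 | (2R)-2-[(S)-[3-(benzyloxy)-4-methoxyphenyl]({(2E)-3-[4-bromo-3-methoxy-5-(prop-2-en-1-yloxy)phenyl]prop-2-en-1-yl}oxy)methyl]oxirane | COc1ccc([C@H](OC/C=C/c2cc(OC)c(Br)c(OCC=C)c2)[C@H]2CO2)cc1OCc1ccccc1 | intermediate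
11 | [(2R,3S,4S)-2-[3-(benzyloxy)-4-methoxyphenyl]-4-{[4-bromo-3-methoxy-5-(prop-2-en-1-yloxy)phenyl]methyl}oxolan-3-yl]methanol | COc1ccc([C@@H]2OC[C@@H](Cc3cc(OC)c(Br)c(OCC=C)c3)[C@H]2CO)cc1OCc1ccccc1 | intermediate
12 | (2R,3S,4S)-2-[3-(benzyloxy)-4-methoxyphenyl]-4-{[4-bromo-3-methoxy-5-(prop-2-en-1-yloxy)phenyl]methyl}-3-[(naphthalen-2-ylmethoxy)methyl]oxolane | COc1ccc([C@@H]2OC[C@@H](Cc3cc(OC)c(Br)c(OCC=C)c3)[C@H]2COCc2ccc3ccccc3c2)cc1OCc1ccccc1 | intermediate
13 | 2-bromo-5-{[(3S,4S,5R)-5-[3-(benzyloxy)-4-methoxyphenyl]-4-[(naphthalen-2-ylmethoxy)methyl]oxolan-3-yl]methyl}-3-methoxyphenol | COc1ccc([C@@H]2OC[C@@H](Cc3cc(OC)c(Br)c(O)c3)[C@H]2COCc2ccc3ccccc3c2)cc1OCc1ccccc1 | intermediate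
14 | (2-bromo-5-{[(3S,4S,5R)-5-[3-(benzyloxy)-4-methoxyphenyl]-4-[(naphthalen-2-ylmethoxy)methyl]oxolan-3-yl]methyl}-3-methoxyphenoxy)(trimethyl)silane | COc1ccc([C@@H]2OC[C@@H](Cc3cc(OC)c(Br)c(O[Si](C)(C)C)c3)[C@H]2COCc2ccc3ccccc3c2)cc1OCc1ccccc1 | intermediate (not isolated)
15 | lithium 5-{[(3S,4S,5R)-5-[3-(benzyloxy)-4-methoxyphenyl]-4-[(naphthalen-2-ylmethoxy)methyl]oxolan-3-yl]methyl}-3-methoxy-2-(trimethylsilyl)phenolate | COc1ccc([C@@H]2OC[C@@H](Cc3cc(OC)c([Si](C)(C)C)c([O-])c3)[C@H]2COCc2ccc3ccccc3c2)cc1OCc1ccccc1.[Li+] | intermediate (not isolated)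
16 | 5-{[(3S,4S,5R)-5-[3-(benzyloxy)-4-methoxyphenyl]-4-[(naphthalen-2-ylmethoxy)methyl]oxolan-3-yl]methyl}-3-methoxy-2-(trimethylsilyl)phenyl trifluoromethanesulfonate | COc1ccc([C@@H]2OC[C@@H](Cc3cc(OC)c([Si](C)(C)C)c(OS(=O)(=O)C(F)(F)F)c3)[C@H]2COCc2ccc3ccccc3c2)cc1OCc1ccccc1 | intermediate
17 | 4-(benzyloxy)-3-methoxybenzaldehyde | COc1cc(C=O)ccc1OCc1ccccc1 | starting material
18 | rac-1-[4-(benzyloxy)-3-methoxyphenyl]prop-2-en-1-ol | COc1cc(C(O)C=C)ccc1OCc1ccccc1 | intermediate
19 | (R)-[4-(benzyloxy)-3-methoxyphenyl][(2S)-oxiran-2-yl]methanol | COc1cc([C@@H](O)[C@@H]2CO2)ccc1OCc1ccccc1 | intermediate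
20 | 1,2-didehydro-3-methoxy-5-{[(3S,4S,5R)-5-[3-(benzyloxy)-4-methoxyphenyl]-4-[(naphthalen-2-ylmethoxy)methyl]oxolan-3-yl]methyl}benzene (aryne) | COc1ccc([C@@H]2OC[C@@H](CC3=CC#CC(OC)=C3)[C@H]2COCc2ccc3ccccc3c2)cc1OCc1ccccc1 | intermediate (not isolated)
21 | sodium 2-{(R)-[4-(benzyloxy)-3-methoxyphenyl][(2S)-oxiran-2-yl]methoxy}-6-methoxy-4-{[(3S,4S,5R)-5-[3-(benzyloxy)-4-methoxyphenyl]-4-[(naphthalen-2-ylmethoxy)methyl]oxolan-3-yl]methyl}benzen-1-ide | COc1ccc([C@@H]2OC[C@@H](Cc3cc(OC)[c-]c(O[C@H](c4ccc(OCc5ccccc5)c(OC)c4)[C@@H]4CO4)c3)[C@H]2COCc2ccc3ccccc3c2)cc1OCc1ccccc1.[Na+] | intermediate (not isolated)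
22 | [(2S,3R)-2-[4-(benzyloxy)-3-methoxyphenyl]-6-{[(3S,4S,5R)-5-[3-(benzyloxy)-4-methoxyphenyl]-4-[(naphthalen-2-ylmethoxy)methyl]oxolan-3-yl]methyl}-4-methoxy-2,3-dihydro-1-benzofuran-3-yl]methanol | COc1ccc([C@@H]2OC[C@@H](Cc3cc(OC)c4c(c3)O[C@H](c3ccc(OCc5ccccc5)c(OC)c3)[C@H]4CO)[C@H]2COCc2ccc3ccccc3c2)cc1OCc1ccccc1 | intermediate
23 | 5-[(2R,3S,4S)-4-{[(2S,3R)-2-(4-hydroxy-3-methoxyphenyl)-3-(hydroxymethyl)-4-methoxy-2,3-dihydro-1-benzofuran-6-yl]methyl}-3-(hydroxymethyl)oxolan-2-yl]-2-methoxyphenol | COc1ccc([C@@H]2OC[C@@H](Cc3cc(OC)c4c(c3)O[C@H](c3ccc(O)c(OC)c3)[C@H]4CO)[C@H]2CO)cc1O | target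

**Step count**

Total steps: 15. Longest linear sequence: 11 steps (steps 1–4, 7–11, 14, 15).

**Steps most likely to fail, with fallbacks**

Step 14 (proposed new method). What may go wrong: the aryl anion is protonated before it closes the ring; the epoxy alkoxide undergoes Payne rearrangement before O-arylation; or the product alkoxide is arylated by further aryne. The fallback uses known chemistry, sets out from bromophenol 13 and epoxy alcohol 19, and rejoins the route at 22. The carbinol centre of 19 is inverted by a Mitsunobu reaction with 4-nitrobenzoic acid (PPh3, DIAD, THF) to (S)-[4-(benzyloxy)-3-methoxyphenyl][(2S)-oxiran-2-yl]methyl 4-nitrobenzoate F1. Methanolysis (K2CO3, MeOH, 0 °C) gives the threo alcohol (S)-[4-(benzyloxy)-3-methoxyphenyl][(2S)-oxiran-2-yl]methanol F2. A second Mitsunobu reaction, with phenol 13 as the acidic partner, inverts the centre again and gives the erythro aryl ether (2S)-2-[(R)-[4-(benzyloxy)-3-methoxyphenyl](2-bromo-5-{[(3S,4S,5R)-5-[3-(benzyloxy)-4-methoxyphenyl]-4-[(naphthalen-2-ylmethoxy)methyl]oxolan-3-yl]methyl}-3-methoxyphenoxy)methyl]oxirane F3. Bromine–lithium exchange (t-BuLi, THF, −78 °C) then starts the Parham cyclization: the aryllithium opens the oxirane 5-exo-tet with inversion and should give 22.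

Step 13. What may go wrong: ionisation of the para-alkoxybenzylic carbinol on the Lewis-acidic Ti(OiPr)4–DIPT catalyst, with loss of configuration or allylic transposition, or a low selectivity factor. The fallback sets out from racemic 18 and comes back at 19. Lipase-catalysed acylation (immobilised Candida antarctica lipase B, vinyl acetate, toluene, rt) should acetylate the (R)-enantiomer to (1R)-1-[4-(benzyloxy)-3-methoxyphenyl]prop-2-en-1-yl acetate F5 and leave (1S)-1-[4-(benzyloxy)-3-methoxyphenyl]prop-2-en-1-ol F4. After separation, hydroxyl-directed epoxidation of F4 with VO(acac)2 and t-BuOOH in CH2Cl2, expected to be erythro-selective, gives 19.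

Step 6. What may go wrong: the same ionisation of the benzylic carbinol during the titanium-mediated resolution. The fallback sets out from aldehyde 7 and comes back at 9. Catalytic enantioselective vinyl transfer (divinylzinc with a chiral β-amino alcohol ligand of the enantiomeric series that directs addition to the Re face of the aldehyde) gives (1R)-1-[3-(benzyloxy)-4-methoxyphenyl]prop-2-en-1-ol F6. Hydroxyl-directed epoxidation with VO(acac)2 and t-BuOOH then gives 9. Here only the carbinol configuration matters, because the oxirane carbon becomes the radical centre in step 8.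

**Further compounds**

F1 | step 14 | (S)-[4-(benzyloxy)-3-methoxyphenyl][(2S)-oxiran-2-yl]methyl 4-nitrobenzoate | COc1cc([C@H](OC(=O)c2ccc(cc2)[N+](=O)[O-])[C@@H]2CO2)ccc1OCc1ccccc1
F2 | step 14 | (S)-[4-(benzyloxy)-3-methoxyphenyl][(2S)-oxiran-2-yl]methanol | COc1cc([C@H](O)[C@@H]2CO2)ccc1OCc1ccccc1
F3 | step 14 | (2S)-2-[(R)-[4-(benzyloxy)-3-methoxyphenyl](2-bromo-5-{[(3S,4S,5R)-5-[3-(benzyloxy)-4-methoxyphenyl]-4-[(naphthalen-2-ylmethoxy)methyl]oxolan-3-yl]methyl}-3-methoxyphenoxy)methyl]oxirane | COc1ccc([C@@H]2OC[C@@H](Cc3cc(OC)c(Br)c(O[C@H](c4ccc(OCc5ccccc5)c(OC)c4)[C@@H]4CO4)c3)[C@H]2COCc2ccc3ccccc3c2)cc1OCc1ccccc1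
F4 | step 13 | (1S)-1-[4-(benzyloxy)-3-methoxyphenyl]prop-2-en-1-ol | COc1cc([C@@H](O)C=C)ccc1OCc1ccccc1
F5 | step 13 | (1R)-1-[4-(benzyloxy)-3-methoxyphenyl]prop-2-en-1-yl acetate | COc1cc([C@H](OC(C)=O)C=C)ccc1OCc1ccccc1
F6 | step 6 | (1R)-1-[3-(benzyloxy)-4-methoxyphenyl]prop-2-en-1-ol | COc1ccc([C@H](O)C=C)cc1OCc1ccccc1
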